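**Strategy**

Everything rests on cutting the 3(2H)-furanone at C1–C10 (germacrane numbering). The C1 ketone and the acyloxy carbon C8 are 1,4-related through the quaternary C10, and the furanone oxygen on C3 is a ready tether, so an asymmetric intramolecular Stetter reaction of a β-alkoxy aldehyde onto a vinylogous thiocarbonate closes the five-membered oxacycle, forms C1–C10 and sets the C10 stereocentre under catalyst control in one operation. The precursor is an acyclic allyl vinyl ether assembled from an allylic alcohol and an alkynoic thioester. The thioester carbon later becomes the C8 aldehyde for a chromium-mediated Barbier closure of the ten-membered ring onto a bromomethyl butenolide.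

Key step: step 9

Remark on the chemistry: positions are given in germacrane numbering (C1 furanone ketone, C2=C3 furanone alkene, C4=C5 alkene, C6 lactone carbinol, C7, C8 acyloxy carbon, C9 methylene, C10 quaternary carbon, C11–C13 methylene lactone, C14 methyl, C15 acetoxymethyl); the ligand and triazolium antipodes shown are assumed to give the stated facial sense and would be exchanged for their mirror images otherwise; compounds 9, 12, 13 and 14 are mixtures of C3 epimers, a centre that becomes sp2 in step 10.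

**Route**

Step 1
Reactants: 1 acrolein; 2 tert-butyldimethyl(prop-2-yn-1-yloxy)silane
Product: 3 (3S)-6-[(tert-butyldimethylsilyl)oxy]hex-1-en-4-yn-3-ol
Conditions: Me2Zn, (R,R)-2,6-bis{[2-(hydroxydiphenylmethyl)pyrrolidin-1-yl]methyl}-4-methylphenol (ProPhenol ligand, 20 mol %), Ph3P=O (40 mol %), toluene, 4 °C; aq. NH4Cl
Reagents that add atoms: none
Why: Catalytic asymmetric alkynylation of an unsaturated aldehyde by a zinc alkynylide under the dinuclear zinc–ProPhenol catalyst should deliver the alkynyl group to the Re face of acrolein and so set C6 as (S).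

Step 2
Reactants: 3 (3S)-6-[(tert-butyldimethylsilyl)oxy]hex-1-en-4-yn-3-ol
Product: 5 (3S,4Z)-6-[(tert-butyldimethylsilyl)oxy]-5-iodohexa-1,4-dien-3-ol, via cyclic vinylalanate 4 (not isolated)
Conditions: NaAlH2(OCH2CH2OMe)2, THF, 0 °C; EtOAc; then I2, −78 °C
Reagents that add atoms: iodine, II
Why: Hydroxyl-directed trans-hydroalumination of the propargylic alcohol puts aluminium on the distal alkyne carbon C4 anti to the new C5–H, and iodinolysis with retention gives the (Z)-vinyl iodide that fixes the later C4=C5 geometry.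

Step 3
Reactants: 5 (3S,4Z)-6-[(tert-butyldimethylsilyl)oxy]-5-iodohexa-1,4-dien-3-ol
Product: 6 (3S,4Z)-3,6-bis[(tert-butyldimethylsilyl)oxy]-5-iodohexa-1,4-diene
Conditions: TBSCl, imidazole, DMF, rt
Reagents that add atoms: tert-butyldimethylsilyl chloride, C[Si](C)(Cl)C(C)(C)C
Why: Standard silylation masks the C6 carbinol so that only the C3 hydroxyl made in step 5 can act as the oxa-Michael donor.

Step 4
Reactants: 7 3,3-diethoxypropan-1-ol
Product: 8 3,3-diethoxypropanal
Conditions: 2,2,6,6-tetramethylpiperidin-1-oxyl (TEMPO, 1 mol %), KBr, NaOCl, NaHCO3, CH2Cl2/H2O, 0 °C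
Reagents that add atoms: none
Why: Nitroxyl-catalysed hypochlorite oxidation (Anelli oxidation) of the primary alcohol stops at the aldehyde, and the buffered basic medium leaves the acetal intact.

Step 5
Reactants: 6 (3S,4Z)-3,6-bis[(tert-butyldimethylsilyl)oxy]-5-iodohexa-1,4-diene; 8 3,3-diethoxypropanal
Product: 9 (4Z,6S)-6-[(tert-butyldimethylsilyl)oxy]-4-{[(tert-butyldimethylsilyl)oxy]methyl}-1,1-diethoxyocta-4,7-dien-3-ol (C3 epimers)
Conditions: CrCl2 (6 equiv), NiCl2 (2 mol %), DMSO, rt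
Reagents that add atoms: none
Why: Nozaki–Hiyama–Kishi coupling turns the hindered vinyl iodide into a vinylchromium species that adds to the aldehyde with retention of alkene geometry; the C3 carbinol forms as both epimers, which is immaterial because C3 becomes sp2 in step 10.

Step 6
Reactants: 10 but-2-ynoic acid
Product: 11 S-ethyl but-2-ynethioate
Conditions: EtSH, N,N'-dicyclohexylcarbodiimide (DCC), 4-(dimethylamino)pyridine (DMAP, 5 mol %), CH2Cl2, 0 °C
Reagents that add atoms: ethanethiol, CCS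
Why: Steglich thioesterification gives the thioester, chosen because it is a competent Stetter acceptor and can later be reduced to the aldehyde in the presence of ketone and ester groups.

Step 7
Reactants: 9 (4Z,6S)-6-[(tert-butyldimethylsilyl)oxy]-4-{[(tert-butyldimethylsilyl)oxy]methyl}-1,1-diethoxyocta-4,7-dien-3-ol (C3 epimers); 11 S-ethyl but-2-ynethioate
Product: 12 S-ethyl (2E)-3-{[(4Z,6S)-6-[(tert-butyldimethylsilyl)oxy]-4-{[(tert-butyldimethylsilyl)oxy]methyl}-1,1-diethoxyocta-4,7-dien-3-yl]oxy}but-2-enethioate (C3 epimers)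
Conditions: PMe3 (15 mol %), CH2Cl2, 0 °C to rt
Reagents that add atoms: none
Why: Phosphine-catalysed oxa-Michael addition of the secondary alcohol to the activated alkyne should give the (E)-β-alkoxy crotonate thioester, and the mild conditions stay far below the temperature of a Claisen rearrangement of the allyl vinyl ether.

Step 8
Reactants: 12 S-ethyl (2E)-3-{[(4Z,6S)-6-[(tert-butyldimethylsilyl)oxy]-4-{[(tert-butyldimethylsilyl)oxy]methyl}-1,1-diethoxyocta-4,7-dien-3-yl]oxy}but-2-enethioate (C3 epimers)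
Product: 13 S-ethyl (2E)-3-{[(4Z,6S)-6-[(tert-butyldimethylsilyl)oxy]-4-{[(tert-butyldimethylsilyl)oxy]methyl}-1-oxoocta-4,7-dien-3-yl]oxy}but-2-enethioate (C3 epimers)
Conditions: oxalic acid (10 % aq.) on silica gel, CH2Cl2, rt
Reagents that add atoms: water, O
Why: Mild acid hydrolysis of the diethyl acetal frees the C1 aldehyde while the vinylogous thiocarbonate, deactivated towards protonation by conjugation, and the silyl ethers should survive.

Step 9
Reactants: 13 S-ethyl (2E)-3-{[(4Z,6S)-6-[(tert-butyldimethylsilyl)oxy]-4-{[(tert-butyldimethylsilyl)oxy]methyl}-1-oxoocta-4,7-dien-3-yl]oxy}but-2-enethioate (C3 epimers)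
Product: 14 S-ethyl 2-{(2R)-5-[(2Z,4S)-1,4-bis[(tert-butyldimethylsilyl)oxy]hexa-2,5-dien-2-yl]-2-methyl-3-oxooxolan-2-yl}ethanethioate (C3 epimers; ring C2 = C10)
Conditions: (5aR,10bS)-2-(pentafluorophenyl)-5a,10b-dihydro-4H,6H-indeno[2,1-b][1,2,4]triazolo[4,3-d][1,4]oxazin-2-ium tetrafluoroborate (20 mol %), KN(SiMe3)2 (18 mol %), toluene, 23 °C
Reagents that add atoms: none
Why: The triazolylidene adds to the C1 aldehyde to give the Breslow intermediate, whose acyl-anion carbon attacks C10, the β-carbon of the tethered vinylogous thiocarbonate, and proton transfer with release of the carbene gives the ketone (intramolecular Stetter reaction). The closest known reaction type is the catalytic asymmetric Stetter cyclisation of oxygen-tethered aldehydes onto β,β-disubstituted acceptors, which gives 2,2-disubstituted 3-oxo oxacycles. The oxolanone ring closes in the 5-exo-trig mode, with the oxygen on C3 as tether and C9 left exocyclic. The new quaternary centre C10 is controlled by the chiral aminoindanol-derived carbene, which with the (E)-acceptor should leave the Si face of C10 open and so give (R). The step needs conjugate addition to win over benzoin coupling and over β-elimination of the vinylogous thiocarboxylate from the aldehyde, which the fast five-membered exo closure, the aprotic medium and a base charge below the triazolium loading should secure; the existing C3 centre (both epimers) lies across the forming ring from C10 and is expected to be overridden by the catalyst.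

Step 10
Reactants: 14 S-ethyl 2-{(2R)-5-[(2Z,4S)-1,4-bis[(tert-butyldimethylsilyl)oxy]hexa-2,5-dien-2-yl]-2-methyl-3-oxooxolan-2-yl}ethanethioate (C3 epimers)
Product: 16 S-ethyl 2-{(2R)-5-[(2Z,4S)-1,4-bis[(tert-butyldimethylsilyl)oxy]hexa-2,5-dien-2-yl]-2-methyl-3-oxo-2,3-dihydrofuran-2-yl}ethanethioate, via trimethylsilyl enol ether 15 (not isolated)
Conditions: Me3SiOTf, Et3N, CH2Cl2, −78 to 0 °C; then Pd(OAc)2 (1.1 equiv), MeCN, rt
Reagents that add atoms: none
Why: The ketone can enolise only towards C2 because C10 is quaternary, and Saegusa–Ito oxidation of the silyl enol ether (β-hydride elimination of the C3–H) gives the 3(2H)-furanone and merges both C3 epimers into one compound.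

Step 11
Reactants: 16 S-ethyl 2-{(2R)-5-[(2Z,4S)-1,4-bis[(tert-butyldimethylsilyl)oxy]hexa-2,5-dien-2-yl]-2-methyl-3-oxo-2,3-dihydrofuran-2-yl}ethanethioate
Product: 17 S-ethyl 2-{(2R)-5-[(2Z,4S)-1,4-dihydroxyhexa-2,5-dien-2-yl]-2-methyl-3-oxo-2,3-dihydrofuran-2-yl}ethanethioate
Conditions: HF·pyridine, pyridine, THF, 0 °C to rt
Reagents that add atoms: none
Why: Buffered fluoride desilylation removes both silyl ethers without touching the thioester or the furanone, and the cold buffered medium limits ionisation of the bis-allylic C6 alcohol.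

Step 12
Reactants: 17 S-ethyl 2-{(2R)-5-[(2Z,4S)-1,4-dihydroxyhexa-2,5-dien-2-yl]-2-methyl-3-oxo-2,3-dihydrofuran-2-yl}ethanethioate
Product: 18 S-ethyl 2-{(2R)-5-[(2Z,4S)-1-acetoxy-4-hydroxyhexa-2,5-dien-2-yl]-2-methyl-3-oxo-2,3-dihydrofuran-2-yl}ethanethioate
Conditions: Ac2O (1.1 equiv), 2,4,6-collidine, CH2Cl2, −20 °C
Reagents that add atoms: acetic anhydride, CC(=O)OC(C)=O
Why: Selective acylation: the primary C15 hydroxyl reacts much faster than the hindered secondary C6 hydroxyl at low temperature with a weak base.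

Step 13
Reactants: 18 S-ethyl 2-{(2R)-5-[(2Z,4S)-1-acetoxy-4-hydroxyhexa-2,5-dien-2-yl]-2-methyl-3-oxo-2,3-dihydrofuran-2-yl}ethanethioate
Product: 19 (2Z,4S)-4-hydroxy-2-[(5R)-5-methyl-4-oxo-5-(2-oxoethyl)-4,5-dihydrofuran-2-yl]hexa-2,5-dien-1-yl acetate
Conditions: Et3SiH, Pd on CaCO3 poisoned with Pb(OAc)2 (Lindlar catalyst, 10 mol % Pd), acetone, rt
Reagents that add atoms: none
Why: Fukuyama reduction (palladium-catalysed hydrosilane reduction of the thioester through an acylpalladium species) gives the C8 aldehyde without reducing the ketone or the acetate, and the poisoned catalyst should spare the alkenes.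

Step 14
Reactants: 19 (2Z,4S)-4-hydroxy-2-[(5R)-5-methyl-4-oxo-5-(2-oxoethyl)-4,5-dihydrofuran-2-yl]hexa-2,5-dien-1-yl acetate; 20 2-(bromomethyl)prop-2-enoic acid
Product: 21 (3S,4Z)-6-acetoxy-5-[(5R)-5-methyl-4-oxo-5-(2-oxoethyl)-4,5-dihydrofuran-2-yl]hexa-1,4-dien-3-yl 2-(bromomethyl)prop-2-enoate
Conditions: DCC, DMAP (5 mol %), CH2Cl2, −10 °C
Reagents that add atoms: none
Why: Steglich esterification acylates the only free hydroxyl (C6) with retention of configuration, and low temperature with little DMAP limits attack on the allylic bromide.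

Step 15
Reactants: 21 (3S,4Z)-6-acetoxy-5-[(5R)-5-methyl-4-oxo-5-(2-oxoethyl)-4,5-dihydrofuran-2-yl]hexa-1,4-dien-3-yl 2-(bromomethyl)prop-2-enoate
Product: 22 (2Z)-3-[(2R)-4-(bromomethyl)-5-oxo-2,5-dihydrofuran-2-yl]-2-[(5R)-5-methyl-4-oxo-5-(2-oxoethyl)-4,5-dihydrofuran-2-yl]prop-2-en-1-yl acetate
Conditions: second-generation Grubbs catalyst (5 mol %), CH2Cl2, 40 °C
Reagents that add atoms: none
Why: Ring-closing metathesis between the vinyl group on C6 and the 1,1-disubstituted acrylate forms the five-membered butenolide (C7=C11) with loss of ethylene, while the trisubstituted C4=C5 alkene and the furanone alkene are too hindered and electron-poor to compete.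

Step 16
Reactants: 22 (2Z)-3-[(2R)-4-(bromomethyl)-5-oxo-2,5-dihydrofuran-2-yl]-2-[(5R)-5-methyl-4-oxo-5-(2-oxoethyl)-4,5-dihydrofuran-2-yl]prop-2-en-1-yl acetate
Product: 23 (4Z,6R,7R,8S,10R)-15-acetoxy-8-hydroxy-1-oxo-3,10-epoxygermacra-2,4,11(13)-trien-12,6-olide
Conditions: CrCl2 (10 equiv), THF (2 mM), rt
Reagents that add atoms: none
Why: Reduction of the allylic bromide gives a 2-(alkoxycarbonyl)allylchromium species that adds through its γ-carbon C7 to the C8 aldehyde (intramolecular Nozaki–Hiyama allylation, a chromium Barbier macrocyclisation of the type used to close ten-membered germacranolide rings); attack on the butenolide face opposite the C5 substituent should set C7 trans to C6, and a closed chair transition state with the (E)-configured allyl unit should give the 7,8-anti relationship, that is (8S).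

Step 17
Reactants: 23 (4Z,6R,7R,8S,10R)-15-acetoxy-8-hydroxy-1-oxo-3,10-epoxygermacra-2,4,11(13)-trien-12,6-olide
Product: 24 (4Z,6R,7R,8S,10R)-15-acetoxy-8-(methacryloyloxy)-1-oxo-3,10-epoxygermacra-2,4,11(13)-trien-12,6-olide (CNP0179932.1)
Conditions: methacrylic anhydride, Et3N, DMAP (10 mol %), CH2Cl2, 0 °C
Reagents that add atoms: methacrylic anhydride, C=C(C)C(=O)OC(=O)C(C)=C
Why: DMAP-catalysed acylation of the secondary C8 alcohol with the anhydride installs the methacrylate without touching any stereocentre.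

**Compound list**

1 | acrolein | C=CC=O | starting material
2 | tert-butyldimethyl(prop-2-yn-1-yloxy)silane | C#CCO[Si](C)(C)C(C)(C)C | starting material
3 | (3S)-6-[(tert-butyldimethylsilyl)oxy]hex-1-en-4-yn-3-ol | C=C[C@H](O)C#CCO[Si](C)(C)C(C)(C)C | intermediate
4 | cyclic vinylalanate (sodium salt; five-membered O–Al–C4=C5–C6 ring, two 2-methoxyethoxy ligands on Al) | C=C[C@@H]1O[Al-](OCCOC)(OCCOC)C(CO[Si](C)(C)C(C)(C)C)=C1.[Na+] | intermediate
5 | (3S,4Z)-6-[(tert-butyldimethylsilyl)oxy]-5-iodohexa-1,4-dien-3-ol | C=C[C@H](O)/C=C(\I)CO[Si](C)(C)C(C)(C)C | intermediate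
6 | (3S,4Z)-3,6-bis[(tert-butyldimethylsilyl)oxy]-5-iodohexa-1,4-diene | C=C[C@H](O[Si](C)(C)C(C)(C)C)/C=C(\I)CO[Si](C)(C)C(C)(C)C | intermediate
7 | 3,3-diethoxypropan-1-ol | CCOC(CCO)OCC | starting material
8 | 3,3-diethoxypropanal | CCOC(CC=O)OCC | intermediate
9 | (4Z,6S)-6-[(tert-butyldimethylsilyl)oxy]-4-{[(tert-butyldimethylsilyl)oxy]methyl}-1,1-diethoxyocta-4,7-dien-3-ol (C3 epimers) | CCOC(CC(O)/C(CO[Si](C)(C)C(C)(C)C)=C\[C@@H](O[Si](C)(C)C(C)(C)C)C=C)OCC | intermediate
10 | but-2-ynoic acid | CC#CC(=O)O | starting material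
11 | S-ethyl but-2-ynethioate | CC#CC(=O)SCC | intermediate
12 | S-ethyl (2E)-3-{[(4Z,6S)-6-[(tert-butyldimethylsilyl)oxy]-4-{[(tert-butyldimethylsilyl)oxy]methyl}-1,1-diethoxyocta-4,7-dien-3-yl]oxy}but-2-enethioate (C3 epimers) | CCOC(CC(O/C(C)=C/C(=O)SCC)/C(CO[Si](C)(C)C(C)(C)C)=C\[C@@H](O[Si](C)(C)C(C)(C)C)C=C)OCC | intermediate
13 | S-ethyl (2E)-3-{[(4Z,6S)-6-[(tert-butyldimethylsilyl)oxy]-4-{[(tert-butyldimethylsilyl)oxy]methyl}-1-oxoocta-4,7-dien-3-yl]oxy}but-2-enethioate (C3 epimers) | O=CCC(O/C(C)=C/C(=O)SCC)/C(CO[Si](C)(C)C(C)(C)C)=C\[C@@H](O[Si](C)(C)C(C)(C)C)C=C | intermediate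
14 | S-ethyl 2-{(2R)-5-[(2Z,4S)-1,4-bis[(tert-butyldimethylsilyl)oxy]hexa-2,5-dien-2-yl]-2-methyl-3-oxooxolan-2-yl}ethanethioate (C3 epimers) | CCSC(=O)C[C@@]1(C)OC(CC1=O)/C(CO[Si](C)(C)C(C)(C)C)=C\[C@@H](O[Si](C)(C)C(C)(C)C)C=C | intermediate
15 | S-ethyl 2-{(2R)-5-[(2Z,4S)-1,4-bis[(tert-butyldimethylsilyl)oxy]hexa-2,5-dien-2-yl]-2-methyl-3-[(trimethylsilyl)oxy]-2,5-dihydrofuran-2-yl}ethanethioate | CCSC(=O)C[C@@]1(C)OC(C=C1O[Si](C)(C)C)/C(CO[Si](C)(C)C(C)(C)C)=C\[C@@H](O[Si](C)(C)C(C)(C)C)C=C | intermediate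
16 | S-ethyl 2-{(2R)-5-[(2Z,4S)-1,4-bis[(tert-butyldimethylsilyl)oxy]hexa-2,5-dien-2-yl]-2-methyl-3-oxo-2,3-dihydrofuran-2-yl}ethanethioate | CCSC(=O)C[C@@]1(C)OC(=CC1=O)/C(CO[Si](C)(C)C(C)(C)C)=C\[C@@H](O[Si](C)(C)C(C)(C)C)C=C | intermediate
17 | S-ethyl 2-{(2R)-5-[(2Z,4S)-1,4-dihydroxyhexa-2,5-dien-2-yl]-2-methyl-3-oxo-2,3-dihydrofuran-2-yl}ethanethioate | CCSC(=O)C[C@@]1(C)OC(=CC1=O)/C(CO)=C\[C@@H](O)C=C | intermediate
18 | S-ethyl 2-{(2R)-5-[(2Z,4S)-1-acetoxy-4-hydroxyhexa-2,5-dien-2-yl]-2-methyl-3-oxo-2,3-dihydrofuran-2-yl}ethanethioate | CCSC(=O)C[C@@]1(C)OC(=CC1=O)/C(COC(C)=O)=C\[C@@H](O)C=C | intermediate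
19 | (2Z,4S)-4-hydroxy-2-[(5R)-5-methyl-4-oxo-5-(2-oxoethyl)-4,5-dihydrofuran-2-yl]hexa-2,5-dien-1-yl acetate | O=CC[C@@]1(C)OC(=CC1=O)/C(COC(C)=O)=C\[C@@H](O)C=C | intermediate
20 | 2-(bromomethyl)prop-2-enoic acid | C=C(CBr)C(=O)O | starting material
21 | (3S,4Z)-6-acetoxy-5-[(5R)-5-methyl-4-oxo-5-(2-oxoethyl)-4,5-dihydrofuran-2-yl]hexa-1,4-dien-3-yl 2-(bromomethyl)prop-2-enoate | O=CC[C@@]1(C)OC(=CC1=O)/C(COC(C)=O)=C\[C@@H](OC(=O)C(=C)CBr)C=C | intermediate
22 | (2Z)-3-[(2R)-4-(bromomethyl)-5-oxo-2,5-dihydrofuran-2-yl]-2-[(5R)-5-methyl-4-oxo-5-(2-oxoethyl)-4,5-dihydrofuran-2-yl]prop-2-en-1-yl acetate | O=CC[C@@]1(C)OC(=CC1=O)/C(COC(C)=O)=C\[C@H]1OC(=O)C(CBr)=C1 | intermediate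
23 | (4Z,6R,7R,8S,10R)-15-acetoxy-8-hydroxy-1-oxo-3,10-epoxygermacra-2,4,11(13)-trien-12,6-olide | O[C@H]1C[C@@]2(C)OC(=CC2=O)/C(COC(C)=O)=C\[C@H]2OC(=O)C(=C)[C@H]12 | intermediate
24 | (4Z,6R,7R,8S,10R)-15-acetoxy-8-(methacryloyloxy)-1-oxo-3,10-epoxygermacra-2,4,11(13)-trien-12,6-olide (CNP0179932.1) | C=C(C)C(=O)O[C@H]1C[C@@]2(C)OC(=CC2=O)/C(COC(C)=O)=C\[C@H]2OC(=O)C(=C)[C@H]12 | target

**Step count and risks**

Total steps: 17. Longest linear sequence: 15 (steps 1–3, 5, 7–17).

Steps most likely to fail: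

Step 9. Base-induced β-elimination of the vinylogous thiocarboxylate from the enolisable β-alkoxy aldehyde, or aldehyde self-condensation, may outrun the conjugate addition, and the mismatched C3 epimer may erode facial control at C10. Fallback: the fallback sets out from 13, taken as its (3R)-epimer after chromatographic separation of the epimers at the stage of alcohol 9. Pinnick oxidation (NaClO2, NaH2PO4, 2-methylbut-2-ene, t-BuOH/H2O) would give (3R,4Z,6S)-6-[(tert-butyldimethylsilyl)oxy]-4-{[(tert-butyldimethylsilyl)oxy]methyl}-3-{[(2E)-4-(ethylsulfanyl)-4-oxobut-2-en-2-yl]oxy}octa-4,7-dienoic acid F1. PhSeSePh and PBu3 would convert it into the corresponding Se-phenyl selenoester F2. Acyl radical generation ((Me3Si)3SiH, Et3B, air, benzene, rt) and base-free 5-exo-trig cyclisation onto the vinylogous thiocarbonate follow, in which the C3 substituent should direct a 2,5-cis closure. This would give the (2R,5R)-epimer of 14, where the route resumes.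

Step 16. Intermolecular coupling may compete with ring closure, and a boat-like array enforced by the forming ring may reverse the facial sense at the aldehyde carbon. Fallback: the fallback sets out from 22; the ring closure is run as before and the alcohol obtained is then (4Z,6R,7R,8R,10R)-15-acetoxy-8-hydroxy-1-oxo-3,10-epoxygermacra-2,4,11(13)-trien-12,6-olide F3. Mitsunobu esterification of this alcohol (methacrylic acid, PPh3, diisopropyl azodicarboxylate, toluene, 0 °C) installs the methacrylate with inversion at C8 and rejoins the route at 24.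

Step 13. Over-reduction on the palladium surface (hydrogenation of the vinyl group or hydrogenolysis of the allylic acetate) may accompany thioester reduction. Fallback: the fallback sets out from 16. NaBH4 (EtOH, 0 °C) should reduce the thioester, but not the deactivated vinylogous-ester ketone, to (2R)-5-[(2Z,4S)-1,4-bis[(tert-butyldimethylsilyl)oxy]hexa-2,5-dien-2-yl]-2-(2-hydroxyethyl)-2-methylfuran-3(2H)-one F4. Dess–Martin periodinane (NaHCO3, CH2Cl2) would give {(2R)-5-[(2Z,4S)-1,4-bis[(tert-butyldimethylsilyl)oxy]hexa-2,5-dien-2-yl]-2-methyl-3-oxo-2,3-dihydrofuran-2-yl}acetaldehyde F5. HF·pyridine would give {(2R)-5-[(2Z,4S)-1,4-dihydroxyhexa-2,5-dien-2-yl]-2-methyl-3-oxo-2,3-dihydrofuran-2-yl}acetaldehyde F6. Selective acetylation of the primary hydroxyl (Ac2O, 2,4,6-collidine, −20 °C) rejoins the route at 19.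

Further compounds
F1 | step 9 | (3R,4Z,6S)-6-[(tert-butyldimethylsilyl)oxy]-4-{[(tert-butyldimethylsilyl)oxy]methyl}-3-{[(2E)-4-(ethylsulfanyl)-4-oxobut-2-en-2-yl]oxy}octa-4,7-dienoic acid | OC(=O)C[C@@H](O/C(C)=C/C(=O)SCC)/C(CO[Si](C)(C)C(C)(C)C)=C\[C@@H](O[Si](C)(C)C(C)(C)C)C=C
F2 | step 9 | Se-phenyl (3R,4Z,6S)-6-[(tert-butyldimethylsilyl)oxy]-4-{[(tert-butyldimethylsilyl)oxy]methyl}-3-{[(2E)-4-(ethylsulfanyl)-4-oxobut-2-en-2-yl]oxy}octa-4,7-dieneselenoate | O=C(C[C@@H](O/C(C)=C/C(=O)SCC)/C(CO[Si](C)(C)C(C)(C)C)=C\[C@@H](O[Si](C)(C)C(C)(C)C)C=C)[Se]c1ccccc1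
F3 | step 16 | (4Z,6R,7R,8R,10R)-15-acetoxy-8-hydroxy-1-oxo-3,10-epoxygermacra-2,4,11(13)-trien-12,6-olide | O[C@@H]1C[C@@]2(C)OC(=CC2=O)/C(COC(C)=O)=C\[C@H]2OC(=O)C(=C)[C@H]12
F4 | step 13 | (2R)-5-[(2Z,4S)-1,4-bis[(tert-butyldimethylsilyl)oxy]hexa-2,5-dien-2-yl]-2-(2-hydroxyethyl)-2-methylfuran-3(2H)-one | OCC[C@@]1(C)OC(=CC1=O)/C(CO[Si](C)(C)C(C)(C)C)=C\[C@@H](O[Si](C)(C)C(C)(C)C)C=C
F5 | step 13 | {(2R)-5-[(2Z,4S)-1,4-bis[(tert-butyldimethylsilyl)oxy]hexa-2,5-dien-2-yl]-2-methyl-3-oxo-2,3-dihydrofuran-2-yl}acetaldehyde | O=CC[C@@]1(C)OC(=CC1=O)/C(CO[Si](C)(C)C(C)(C)C)=C\[C@@H](O[Si](C)(C)C(C)(C)C)C=C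
F6 | step 13 | {(2R)-5-[(2Z,4S)-1,4-dihydroxyhexa-2,5-dien-2-yl]-2-methyl-3-oxo-2,3-dihydrofuran-2-yl}acetaldehyde | O=CC[C@@]1(C)OC(=CC1=O)/C(CO)=C\[C@@H](O)C=C
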